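Compound numbers are those of the steps and of the compound list below. Rings are lettered A to H from the 2,4,6-trioxygenated end of the chain to the 3,4,5-trioxygenated end.

## Analysis of the target

Target 40 is a linear octamer of benzene rings joined only by seven diaryl ether oxygens and carrying 21 free phenolic hydroxyls; there is no carbon–carbon bond between rings, no fused ring and no stereocentre, so the whole problem is connectivity and regiochemistry. Ring A is a 2,4,6-trihydroxyphenyl ether and ring H a 3,4,5-trihydroxyphenyl ether. Rings B, D and F are 1,4-diether rings with hydroxyls at C3 and C5, so one ether oxygen sits on a carbon between two ring hydrogens and the other on a carbon between two oxygens. Rings C, E and G are pentaoxygenated, with two vicinal aryloxy groups, three contiguous hydroxyls and a single ring hydrogen. The free polyphenol is oxidised by air, most readily in base, so it should appear only in the last step and under neutral, reducing conditions, which is what benzyl ethers allow. The hard bonds are the B–C, D–E and F–G ethers: each joins an oxygen flanked by two ortho substituents to a carbon that has a further aryloxy neighbour, the worst case for an aryl halide coupling. The plan rests on ring E, numbered C1 (oxygen to ring D), C2 (oxygen to ring F), C3 to C5 (hydroxyls) and C6 (hydrogen): with C4 and C5 written as carbonyls it is a 3-alkoxy ortho-quinone whose C1 and C2 are the enone β-carbons, the positions at which 4,5-dihalo ortho-quinones exchange halide for oxygen nucleophiles. Ring E can therefore enter as quinone 36, an electrophile on both flanks, with rings D and F as phenols.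

## Retrosynthetic reasoning

40 from 38. The 19 benzyl–oxygen bonds and the two quinone carbonyls of 38 are taken back in one hydrogenation. Nothing else frees 21 hydroxyls under neutral conditions, and 38 is the oxidation state in which the key step delivers ring E, so no separate redox adjustment is needed.

38 from 36, 30 and 35. The ring E C1–O bond (to ring D) and C2–O bond (to ring F) are cut. The cut is central, so it divides the octamer into a four-ring and a three-ring phenol, and it removes the D–E ether, which is one of the hindered kind. Forward, the hindered phenoxide of 30 must go to quinone C5 and the phenoxide of 35 to quinone C4, each by addition and loss of bromide, without electron transfer between phenoxide and quinone.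

36 from 6, 4, 3, 1 and 2. The quinone is made from catechol 6 by oxidation just before use. The bromines of 6 cannot be introduced by brominating a 3-alkoxycatechol that still has three ring hydrogens. Substitution there goes first to C4 and C6, the carbons ortho or para to two oxygens, so the 4,6-dibromide would result and the two leaving groups of the quinone would not be neighbours. The C6 position is therefore blocked by a carboxyl group during bromination. 6 comes from ester 4 by hydrolysis and decarboxylation, 4 from 3 by bromination of its only two free positions, and 3 from 1 and 2 by etherifying the one hydroxyl para to the ester.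

30 from 10, 16 and 21. The three ethers of the tetramer are cut one after another from the ring D end: 30 from aldehyde 28, 28 from 27 and 16, 27 from aldehyde 25, 25 from 24 and 21, 24 from aldehyde 22, and 22 from 10 and 16. In every cut the phenol is the hindered, electron-rich partner and the bromide is activated by an ortho or para formyl group; this is the polarity copper-catalysed etherification tolerates. The formyl group is then turned into the next phenol by Baeyer–Villiger oxidation, so no protecting group is moved. Quinone 36 could in principle also deliver ring C, but that would put the least secure reaction of the plan into the fragment synthesis.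

35 from 12, 21 and 19. The trimer is cut the same way: 35 from its allyl ether 34, 34 from 33 and 19, 33 from aldehyde 31, and 31 from 12 and 21. The allyl group marks the ring F oxygen that must be free in the key step and is the only protecting group in the route that is not benzyl.

Building blocks. Phenols 10 and 12 both come from hydroquinone 9 by alkylating its unhindered hydroxyl with 2 or 11; 9 comes from 7 by para-oxidation and reduction. Bromide 16 comes from 13 and 14 by displacement of the two fluorines, one after the other. The rings with three adjacent benzyloxy groups are cut back to the same aldehyde: bromide 21 comes from 19 by formylation, 19 from phenol 18 and 2 by O-benzylation, and 18 from 16 by the Baeyer–Villiger oxidation that is also used along the chain. In this way 16 supplies rings B and D as it stands, and rings C, G and H after its formyl carbon has been exchanged for a third oxygen.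

## Alternatives that were turned down

Alternative 1: Ring C is made from a four-membered ring instead of being bought as an arene. The racemic cyclobutenone A2, which carries a silyloxy group and an (E)-2-aryloxyvinyl group on the same ring carbon with rings A and B on the vinyl oxygen, is heated. The four-membered ring opens to a dienylketene, which closes by 6π electrocyclisation and tautomerises to the ring A-to-C trimer A1. A1 has a free hydroxyl where ring D will be attached and a silyl ether para to it. In its favour, the substitution pattern of a pentaoxygenated ring is fixed by construction, the two oxygens that must be distinguished come out distinguished, and no phenoxide ever meets an oxidant. On that regiochemical certainty it is stronger than the chosen step, which depends on an electrophilicity difference between two quinone carbons. Against it, the step makes one carbon–carbon bond of one of three identical ring types and joins nothing. A2 needs a vinyl organometallic made in the presence of five benzyl ethers, the silyl ether must later be exchanged, and five further ethers remain to be made in a linear sequence. The chosen strategy offers in exchange two ether bonds and the union of two large fragments in one operation, from phenols alone.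

Alternative 2: Ring A is assembled last. The aryloxymalonate A4, which carries rings B to H on its oxygen, is condensed with dimethyl 3-oxoglutarate A5 under alkoxide base. Two Claisen acylations close ring A as the diester A3. In its favour, the A–B ether is never made by arylation, the oxygen pattern of ring A cannot be wrong, and A4 comes from a simple phenol alkylation; for that one bond it is at least as good as step 11. Against it, the A–B ether is the easiest of the seven, since a hindered phenol and an unhindered activated bromide are what copper handles well. The step presupposes the whole seven-ring phenol, so the synthesis is fully linear. Two ester groups must afterwards be hydrolysed and lost from a molecule that then has an unprotected, air-sensitive ring A. The hindered central ethers are not addressed at all, and these are what the chosen strategy solves.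

Alternative 3: Ring D is built by a Danheiser benzannulation. The racemic cyclobutenone A7, bearing rings E to H on its aryloxy group, is heated with the ethynyl ether A8 of the ring A-to-C trimer. Cycloaddition, ring opening and 6π electrocyclisation give the octamer A6 with ring D as a free phenol and an ethyl ether. In its favour, it is as convergent as the chosen step, it builds a ring, and its regiochemistry follows from the pericyclic sequence and not from order of addition; on site control it is the stronger proposal. Against it, both partners are long to make: an aryl ethynyl ether of a three-ring polyether and a cyclobutenone carrying four rings. Ynol ethers are thermally fragile at the temperatures needed. A6 carries an ethyl ether that hydrogenolysis does not remove, so the end game would need a Lewis acid dealkylation on the full octamer. The chosen strategy offers partners that are two phenols and one small quinone, and an end game of hydrogenolysis alone.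

Key step: step 22

Remark: 1, 7 and 13 are taken as catalogue compounds; 36 is not stored but made immediately before step 22.

## Route

Step 1
Reactants: 1 methyl 2,3,4-trihydroxybenzoate; 2 benzyl bromide
Product: 3 methyl 4-(benzyloxy)-2,3-dihydroxybenzoate
Conditions: BnBr (1.05 equiv), KHCO3, DMF, 40 °C, Ar
Reagents that add atoms: none
Why: Williamson etherification under weak base; only the 4-hydroxyl, para to the ester, is acidic enough for hydrogencarbonate, the 2-hydroxyl is held in a hydrogen bond to the ester carbonyl and the 3-hydroxyl is the least acidic.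

Step 2
Reactants: 3 methyl 4-(benzyloxy)-2,3-dihydroxybenzoate
Product: 4 methyl 4-(benzyloxy)-5,6-dibromo-2,3-dihydroxybenzoate
Conditions: Br2 (2.1 equiv), NaOAc, AcOH, 15 °C → rt
Reagents that add atoms: bromine, BrBr
Why: Electrophilic aromatic bromination of the only two free positions (C5 ortho to the benzyloxy group and para to the 2-hydroxyl, C6 para to the 3-hydroxyl); the ester blocks the position that would otherwise react first and, unlike a free acid, cannot be lost by ipso attack; acetate takes up HBr so the benzyl ether should survive.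

Step 3
Reactants: 4 methyl 4-(benzyloxy)-5,6-dibromo-2,3-dihydroxybenzoate
Product: 6 3-(benzyloxy)-4,5-dibromobenzene-1,2-diol, via dibromo acid 5 (not isolated)
Conditions: KOH (excess), DMSO/H2O, 90 °C, Ar; HCl to pH 2; dioxane/H2O, 100 °C
Reagents that add atoms: none
Why: Saponification of a salicylate ester, run under forcing conditions because the ester lies between a bromine and a phenoxide, then thermal protodecarboxylation by ipso protonation at a carbon ortho to hydroxyl and para to benzyloxy; this is the classical use of a carboxyl as a removable blocking group on halogenated resorcinol-type rings.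

Step 4
Reactants: 7 3,5-bis(benzyloxy)phenol
Product: 9 2,6-bis(benzyloxy)benzene-1,4-diol, via quinone 8 (not isolated)
Conditions: (KSO3)2NO (2.2 equiv), KH2PO4, H2O/acetone, rt; then Na2S2O4, H2O/EtOAc
Reagents that add atoms: potassium nitrosodisulfonate, [K+].[K+].[O]N(S(=O)(=O)[O-])S(=O)(=O)[O-]
Why: Teuber oxidation of a phenol with a free para position gives the para-quinone regiospecifically; dithionite reduces it to the hydroquinone in the same work-up.

Step 5
Reactants: 9 2,6-bis(benzyloxy)benzene-1,4-diol; 2 benzyl bromide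
Product: 10 2,4,6-tris(benzyloxy)phenol
Conditions: BnBr (1.0 equiv), K2CO3 (1.0 equiv), acetone (degassed), 40 °C, Ar
Reagents that add atoms: none
Why: Williamson etherification; the 4-hydroxyl is the more acidic one (meta to two alkoxy groups) and is unhindered, whereas the 1-hydroxyl lies between two benzyloxy groups, so one equivalent of base and halide should alkylate the 4-oxygen.

Step 6
Reactants: 9 2,6-bis(benzyloxy)benzene-1,4-diol; 11 allyl bromide
Product: 12 2,6-bis(benzyloxy)-4-(prop-2-en-1-yloxy)phenol
Conditions: allyl bromide (1.0 equiv), K2CO3 (1.0 equiv), acetone (degassed), 40 °C, Ar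
Reagents that add atoms: none
Why: Williamson etherification with the same site preference as in step 5; the allyl ether is inert to copper coupling and peracid and can later be removed without touching benzyl ethers.

Step 7
Reactants: 13 4-bromo-2,6-difluorobenzaldehyde; 14 benzyl alcohol
Product: 16 2,6-bis(benzyloxy)-4-bromobenzaldehyde, via fluoro monoether 15 (not isolated)
Conditions: BnOH (2.3 equiv), NaH (2.2 equiv), THF/DMF, 0 → 50 °C
Reagents that add atoms: benzyl alcohol (second equivalent), OCc1ccccc1
Why: Two successive nucleophilic aromatic substitutions by sodium benzyloxide; both fluorines are ortho to the formyl group and fluoride is displaced far faster than the para bromide, which is kept for the coupling. The first equivalent of alkoxide gives 15 at 0 °C and the second converts 15 into 16 on warming.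

Step 8
Reactants: 16 2,6-bis(benzyloxy)-4-bromobenzaldehyde
Product: 18 2,6-bis(benzyloxy)-4-bromophenol, via formate 17 (not isolated)
Conditions: mCPBA, CH2Cl2, 0 °C → rt; then K2CO3 (cat.), MeOH
Reagents that add atoms: 3-chloroperbenzoic acid, OOC(=O)c1cccc(Cl)c1
Why: Baeyer–Villiger oxidation of an aldehyde flanked by two alkoxy groups; the electron-rich aryl group migrates in preference to hydrogen, and methanolysis of the formate frees a phenol whose oxygen completes the 1,2,3-trioxygen pattern para to the bromine.

Step 9
Reactants: 18 2,6-bis(benzyloxy)-4-bromophenol; 2 benzyl bromide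
Product: 19 1,2,3-tris(benzyloxy)-5-bromobenzene
Conditions: BnBr (1.2 equiv), K2CO3, DMF, 60 °C
Reagents that add atoms: none
Why: Williamson etherification of the one free phenol; the hydroxyl lies between two benzyloxy groups but benzylation of such 2,6-dialkoxyphenols with carbonate in DMF is routine, and the aryl bromide is inert.

Step 10
Reactants: 19 1,2,3-tris(benzyloxy)-5-bromobenzene
Product: 21 2,3,4-tris(benzyloxy)-6-bromobenzaldehyde, via iminium chloride 20 (not isolated)
Conditions: POCl3, DMF, 80 °C; then H2O, 50 °C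
Reagents that add atoms: N,N-dimethylformamide, CN(C)C=O; water, O
Why: Vilsmeier–Haack formylation; the two free positions are equivalent, each ortho and para to a benzyloxy group, so only one aldehyde can form, with the bromine ortho to the new formyl group.

Step 11
Reactants: 10 2,4,6-tris(benzyloxy)phenol; 16 2,6-bis(benzyloxy)-4-bromobenzaldehyde
Product: 22 2,6-bis(benzyloxy)-4-[2,4,6-tris(benzyloxy)phenoxy]benzaldehyde
Conditions: CuI (10 mol %), picolinic acid (20 mol %), K3PO4, DMSO, 90 °C
Reagents that add atoms: none
Why: Ullmann-type copper-catalysed diaryl ether synthesis; the hindered, electron-rich phenol is the nucleophile and the bromide is unhindered and activated by the para formyl group.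

Step 12
Reactants: 22 2,6-bis(benzyloxy)-4-[2,4,6-tris(benzyloxy)phenoxy]benzaldehyde
Product: 24 2,6-bis(benzyloxy)-4-[2,4,6-tris(benzyloxy)phenoxy]phenol, via formate 23 (not isolated)
Conditions: mCPBA, CH2Cl2, 0 °C → rt; then K2CO3 (cat.), MeOH
Reagents that add atoms: 3-chloroperbenzoic acid, OOC(=O)c1cccc(Cl)c1
Why: Baeyer–Villiger oxidation; the aryl group with two ortho oxygens migrates in preference to hydrogen, and methanolysis of the formate frees the phenol between the two benzyloxy groups.

Step 13
Reactants: 24 2,6-bis(benzyloxy)-4-[2,4,6-tris(benzyloxy)phenoxy]phenol; 21 2,3,4-tris(benzyloxy)-6-bromobenzaldehyde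
Product: 25 2,3,4-tris(benzyloxy)-6-{2,6-bis(benzyloxy)-4-[2,4,6-tris(benzyloxy)phenoxy]phenoxy}benzaldehyde
Conditions: CuI (10 mol %), picolinic acid (20 mol %), K3PO4, DMSO, 100 °C
Reagents that add atoms: none
Why: Ullmann-type etherification; the bromide is ortho to the formyl group and has only a hydrogen as its other neighbour, so the hindered phenoxide meets an activated and accessible carbon.

Step 14
Reactants: 25 ring A-to-C aldehyde
Product: 27 2,3,4-tris(benzyloxy)-6-{2,6-bis(benzyloxy)-4-[2,4,6-tris(benzyloxy)phenoxy]phenoxy}phenol, via formate 26 (not isolated)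
Conditions: mCPBA, CH2Cl2, 0 °C → rt; then K2CO3 (cat.), MeOH
Reagents that add atoms: 3-chloroperbenzoic acid, OOC(=O)c1cccc(Cl)c1
Why: Baeyer–Villiger oxidation as in step 12; it places the new hydroxyl on ring C between the ring B aryloxy group and a benzyloxy group, where ring D belongs.

Step 15
Reactants: 27 ring A-to-C phenol; 16 2,6-bis(benzyloxy)-4-bromobenzaldehyde
Product: 28 ring A-to-D aldehyde, the diaryl ether of 27 with the C4 carbon of 16
Conditions: CuI (15 mol %), picolinic acid (30 mol %), K3PO4, DMSO, 100 °C
Reagents that add atoms: none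
Why: Ullmann-type etherification of the same kind as step 11: hindered phenol, unhindered bromide activated by a para formyl group.

Step 16
Reactants: 28 ring A-to-D aldehyde
Product: 30 ring A-to-D tetramer phenol with the free hydroxyl on ring D between two benzyloxy groups, via formate 29 (not isolated)
Conditions: mCPBA, CH2Cl2, 0 °C → rt; then K2CO3 (cat.), MeOH
Reagents that add atoms: 3-chloroperbenzoic acid, OOC(=O)c1cccc(Cl)c1
Why: Baeyer–Villiger oxidation as in step 12; the formyl carbon between the two benzyloxy groups of ring D becomes the phenol needed for the key step.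

Step 17
Reactants: 12 2,6-bis(benzyloxy)-4-(prop-2-en-1-yloxy)phenol; 21 2,3,4-tris(benzyloxy)-6-bromobenzaldehyde
Product: 31 2,3,4-tris(benzyloxy)-6-[2,6-bis(benzyloxy)-4-(prop-2-en-1-yloxy)phenoxy]benzaldehyde
Conditions: CuI (10 mol %), picolinic acid (20 mol %), K3PO4, DMSO, 100 °C
Reagents that add atoms: none
Why: Ullmann-type etherification as in step 13; the allyl ether is inert at this temperature.

Step 18
Reactants: 31 ring F-to-G aldehyde
Product: 33 2,3,4-tris(benzyloxy)-6-[2,6-bis(benzyloxy)-4-(prop-2-en-1-yloxy)phenoxy]phenol, via formate 32 (not isolated)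
Conditions: mCPBA (1.1 equiv), CH2Cl2, 0 °C; then K2CO3 (cat.), MeOH
Reagents that add atoms: 3-chloroperbenzoic acid, OOC(=O)c1cccc(Cl)c1
Why: Baeyer–Villiger oxidation; with one equivalent of peracid at 0 °C the electron-rich aldehyde should react much faster than the isolated terminal double bond of the allyl group.

Step 19
Reactants: 33 ring F-to-G phenol; 19 1,2,3-tris(benzyloxy)-5-bromobenzene
Product: 34 ring F-to-H trimer allyl ether
Conditions: CuI (20 mol %), picolinic acid (40 mol %), K3PO4, DMSO, 110 °C
Reagents that add atoms: none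
Why: Ullmann-type etherification of a hindered phenol with an unhindered aryl bromide that has no activating group; this is the pairing used classically for methylated phlorotannin ethers.

Step 20
Reactants: 34 ring F-to-H trimer allyl ether
Product: 35 ring F-to-H trimer phenol with the free hydroxyl on ring F between two ring hydrogens
Conditions: Pd(PPh3)4 (5 mol %), morpholine, THF, rt
Reagents that add atoms: none
Why: Palladium-catalysed allyl transfer (Tsuji–Trost type) to morpholine frees the phenol under neutral conditions that leave benzyl and diaryl ethers untouched.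

Step 21
Reactants: 6 3-(benzyloxy)-4,5-dibromobenzene-1,2-diol
Product: 36 3-(benzyloxy)-4,5-dibromocyclohexa-3,5-diene-1,2-dione
Conditions: NaIO4, CH2Cl2/H2O, 0 °C; dried (Na2SO4), used at once
Reagents that add atoms: none
Why: Two-electron oxidation of a catechol to its ortho-quinone by periodate; the two bromines and the alkoxy group slow dimerisation, but the quinone is used without storage.

Step 22
Reactants: 36 3-(benzyloxy)-4,5-dibromocyclohexa-3,5-diene-1,2-dione; 30 ring A-to-D tetramer phenol; 35 ring F-to-H trimer phenol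
Product: 38 benzyl-protected octamer with ring E as its ortho-quinone, via monoadduct 37 (not isolated)
Conditions: 30, NaH (1.0 equiv), THF, 0 °C; added to 36 (1.05 equiv), THF, −78 °C; then sodium salt of 35 (1.1 equiv, from NaH), THF/DMF, −78 → −10 °C; AcOH quench
Reagents that add atoms: none
Why: Each carbon–oxygen bond forms by conjugate addition of an aryloxide to a bromine-bearing β-carbon of the ortho-quinone followed by loss of bromide, that is, addition–elimination at a vinylogous acyl bromide. The closest known reaction type is the replacement of the 4- and 5-halogens of ortho-chloranil and related 4,5-dihalo ortho-quinones by alkoxides, aryloxides and amines. No ring closes and no stereocentre is formed. The step needs site selectivity: quinone C5 is the β-carbon of the C1 carbonyl/C6=C5 enone and has no donor on its double bond, whereas C4 is the β-carbon of the enol ether at C3 and receives electron density from the 3-benzyloxy group, so the first phenoxide, that of 30, should attack C5 and give 37. Only the C4 bromide is then left for the phenoxide of 35, and the aryloxy group already on C5 sits on a vinylogous ester carbon and is a poorer leaving group than bromide, so it should not be exchanged. The step also needs substitution to win over electron transfer from phenoxide to quinone: the phenoxide is added to the quinone at −78 °C so that it is never in excess, and 37, with one more donor, is a weaker oxidant than 36, which allows the second, slower substitution to be run warmer. The ring D phenoxide has every ortho and para carbon substituted, so even a radical pair could only recombine at oxygen, and the dissociated sodium salt of 35 in THF/DMF favours attack through oxygen over attack through its free ortho carbons. The planar, highly electrophilic quinone carbon is what lets the 2,6-bis(benzyloxy)phenoxide of ring D form an ether that an aryl halide coupling would resist.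

Step 23
Reactants: 38 benzyl-protected octamer ortho-quinone
Product: 40 target octamer CNP0206369.0, via octamer catechol 39 (not isolated)
Conditions: H2 (1–3 bar), Pd/C (10%), THF/MeOH, rt; filtration under Ar
Reagents that add atoms: none
Why: Catalytic hydrogenation reduces the quinone to the catechol first and then cleaves the nineteen benzyl ethers by hydrogenolysis; diaryl ethers and the aromatic rings are not attacked under these conditions, and the neutral reducing medium protects the polyphenol.

## Compound list

1 | methyl 2,3,4-trihydroxybenzoate | COC(=O)c1ccc(O)c(O)c1O | starting material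
2 | benzyl bromide | BrCc1ccccc1 | starting material
3 | methyl 4-(benzyloxy)-2,3-dihydroxybenzoate | COC(=O)c1ccc(OCc9ccccc9)c(O)c1O | intermediate
4 | methyl 4-(benzyloxy)-5,6-dibromo-2,3-dihydroxybenzoate | COC(=O)c1c(Br)c(Br)c(OCc9ccccc9)c(O)c1O | intermediate
5 | 4-(benzyloxy)-5,6-dibromo-2,3-dihydroxybenzoic acid (not isolated) | OC(=O)c1c(Br)c(Br)c(OCc9ccccc9)c(O)c1O | intermediate
6 | 3-(benzyloxy)-4,5-dibromobenzene-1,2-diol | Oc1cc(Br)c(Br)c(OCc9ccccc9)c1O | intermediate
7 | 3,5-bis(benzyloxy)phenol | Oc1cc(OCc9ccccc9)cc(OCc9ccccc9)c1 | starting material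
8 | 2,6-bis(benzyloxy)cyclohexa-2,5-diene-1,4-dione (not isolated) | O=C1C=C(OCc9ccccc9)C(=O)C(OCc9ccccc9)=C1 | intermediate
9 | 2,6-bis(benzyloxy)benzene-1,4-diol | Oc1cc(OCc9ccccc9)c(O)c(OCc9ccccc9)c1 | intermediate
10 | 2,4,6-tris(benzyloxy)phenol | Oc1c(OCc9ccccc9)cc(OCc9ccccc9)cc1OCc9ccccc9 | intermediate
11 | allyl bromide (3-bromoprop-1-ene) | C=CCBr | starting material
12 | 2,6-bis(benzyloxy)-4-(prop-2-en-1-yloxy)phenol | C=CCOc1cc(OCc9ccccc9)c(O)c(OCc9ccccc9)c1 | intermediate
13 | 4-bromo-2,6-difluorobenzaldehyde | O=Cc1c(F)cc(Br)cc1F | starting material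
14 | benzyl alcohol | OCc1ccccc1 | starting material
15 | 2-(benzyloxy)-4-bromo-6-fluorobenzaldehyde (not isolated) | O=Cc1c(F)cc(Br)cc1OCc9ccccc9 | intermediate
16 | 2,6-bis(benzyloxy)-4-bromobenzaldehyde | O=Cc1c(OCc9ccccc9)cc(Br)cc1OCc9ccccc9 | intermediate
17 | 2,6-bis(benzyloxy)-4-bromophenyl formate (not isolated) | O=COc1c(OCc9ccccc9)cc(Br)cc1OCc9ccccc9 | intermediate
18 | 2,6-bis(benzyloxy)-4-bromophenol | Oc1c(OCc9ccccc9)cc(Br)cc1OCc9ccccc9 | intermediate
19 | 1,2,3-tris(benzyloxy)-5-bromobenzene | Brc1cc(OCc9ccccc9)c(OCc9ccccc9)c(OCc9ccccc9)c1 | intermediate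
20 | N-{[2,3,4-tris(benzyloxy)-6-bromophenyl]methylidene}-N-methylmethanaminium chloride (not isolated) | C[N+](C)=Cc1c(Br)cc(OCc9ccccc9)c(OCc9ccccc9)c1OCc9ccccc9.[Cl-] | intermediate
21 | 2,3,4-tris(benzyloxy)-6-bromobenzaldehyde | O=Cc1c(Br)cc(OCc9ccccc9)c(OCc9ccccc9)c1OCc9ccccc9 | intermediate
22 | 2,6-bis(benzyloxy)-4-[2,4,6-tris(benzyloxy)phenoxy]benzaldehyde (ring A-to-B aldehyde) | O=Cc1c(OCc9ccccc9)cc(Oc2c(OCc9ccccc9)cc(OCc9ccccc9)cc2OCc9ccccc9)cc1OCc9ccccc9 | intermediate
23 | 2,6-bis(benzyloxy)-4-[2,4,6-tris(benzyloxy)phenoxy]phenyl formate (not isolated) | O=COc1c(OCc9ccccc9)cc(Oc2c(OCc9ccccc9)cc(OCc9ccccc9)cc2OCc9ccccc9)cc1OCc9ccccc9 | intermediate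
24 | 2,6-bis(benzyloxy)-4-[2,4,6-tris(benzyloxy)phenoxy]phenol (ring A-to-B phenol) | Oc1c(OCc9ccccc9)cc(Oc2c(OCc9ccccc9)cc(OCc9ccccc9)cc2OCc9ccccc9)cc1OCc9ccccc9 | intermediate
25 | 2,3,4-tris(benzyloxy)-6-{2,6-bis(benzyloxy)-4-[2,4,6-tris(benzyloxy)phenoxy]phenoxy}benzaldehyde (ring A-to-C aldehyde) | O=Cc1c(Oc3c(OCc9ccccc9)cc(Oc2c(OCc9ccccc9)cc(OCc9ccccc9)cc2OCc9ccccc9)cc3OCc9ccccc9)cc(OCc9ccccc9)c(OCc9ccccc9)c1OCc9ccccc9 | intermediate
26 | 2,3,4-tris(benzyloxy)-6-{2,6-bis(benzyloxy)-4-[2,4,6-tris(benzyloxy)phenoxy]phenoxy}phenyl formate (not isolated) | O=COc1c(Oc3c(OCc9ccccc9)cc(Oc2c(OCc9ccccc9)cc(OCc9ccccc9)cc2OCc9ccccc9)cc3OCc9ccccc9)cc(OCc9ccccc9)c(OCc9ccccc9)c1OCc9ccccc9 | intermediate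
27 | 2,3,4-tris(benzyloxy)-6-{2,6-bis(benzyloxy)-4-[2,4,6-tris(benzyloxy)phenoxy]phenoxy}phenol (ring A-to-C phenol) | Oc1c(Oc3c(OCc9ccccc9)cc(Oc2c(OCc9ccccc9)cc(OCc9ccccc9)cc2OCc9ccccc9)cc3OCc9ccccc9)cc(OCc9ccccc9)c(OCc9ccccc9)c1OCc9ccccc9 | intermediate
28 | ring A-to-D aldehyde: 2,6-bis(benzyloxy)-4-(aryloxy)benzaldehyde whose aryl group is 27 without its hydroxyl hydrogen | O=Cc1c(OCc9ccccc9)cc(Oc4c(Oc3c(OCc9ccccc9)cc(Oc2c(OCc9ccccc9)cc(OCc9ccccc9)cc2OCc9ccccc9)cc3OCc9ccccc9)cc(OCc9ccccc9)c(OCc9ccccc9)c4OCc9ccccc9)cc1OCc9ccccc9 | intermediate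
29 | ring A-to-D aryl formate: 28 with OCHO in place of CHO (not isolated) | O=COc1c(OCc9ccccc9)cc(Oc4c(Oc3c(OCc9ccccc9)cc(Oc2c(OCc9ccccc9)cc(OCc9ccccc9)cc2OCc9ccccc9)cc3OCc9ccccc9)cc(OCc9ccccc9)c(OCc9ccccc9)c4OCc9ccccc9)cc1OCc9ccccc9 | intermediate
30 | ring A-to-D tetramer phenol: 28 with OH in place of CHO, the hydroxyl on ring D between two benzyloxy groups | c9ccccc9COc1cc(OCc9ccccc9)c(Oc2cc(OCc9ccccc9)c(Oc3cc(OCc9ccccc9)c(OCc9ccccc9)c(OCc9ccccc9)c3Oc3cc(OCc9ccccc9)c(O)c(OCc9ccccc9)c3)c(OCc9ccccc9)c2)c(OCc9ccccc9)c1 | intermediate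
31 | 2,3,4-tris(benzyloxy)-6-[2,6-bis(benzyloxy)-4-(prop-2-en-1-yloxy)phenoxy]benzaldehyde (ring F-to-G aldehyde) | O=Cc1c(Oc2c(OCc9ccccc9)cc(OCC=C)cc2OCc9ccccc9)cc(OCc9ccccc9)c(OCc9ccccc9)c1OCc9ccccc9 | intermediate
32 | 2,3,4-tris(benzyloxy)-6-[2,6-bis(benzyloxy)-4-(prop-2-en-1-yloxy)phenoxy]phenyl formate (not isolated) | O=COc1c(Oc2c(OCc9ccccc9)cc(OCC=C)cc2OCc9ccccc9)cc(OCc9ccccc9)c(OCc9ccccc9)c1OCc9ccccc9 | intermediate
33 | 2,3,4-tris(benzyloxy)-6-[2,6-bis(benzyloxy)-4-(prop-2-en-1-yloxy)phenoxy]phenol (ring F-to-G phenol) | Oc1c(Oc2c(OCc9ccccc9)cc(OCC=C)cc2OCc9ccccc9)cc(OCc9ccccc9)c(OCc9ccccc9)c1OCc9ccccc9 | intermediate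
34 | ring F-to-H trimer allyl ether: 33 O-arylated with the 3,4,5-tris(benzyloxy)phenyl group | C=CCOc1cc(OCc9ccccc9)c(Oc2cc(OCc9ccccc9)c(OCc9ccccc9)c(OCc9ccccc9)c2Oc3cc(OCc9ccccc9)c(OCc9ccccc9)c(OCc9ccccc9)c3)c(OCc9ccccc9)c1 | intermediate
35 | ring F-to-H trimer phenol: 34 without the allyl group, the hydroxyl on ring F between two ring hydrogens | Oc1cc(OCc9ccccc9)c(Oc2cc(OCc9ccccc9)c(OCc9ccccc9)c(OCc9ccccc9)c2Oc3cc(OCc9ccccc9)c(OCc9ccccc9)c(OCc9ccccc9)c3)c(OCc9ccccc9)c1 | intermediate
36 | 3-(benzyloxy)-4,5-dibromocyclohexa-3,5-diene-1,2-dione | O=C1C(=O)C(OCc9ccccc9)=C(Br)C(Br)=C1 | intermediate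
37 | monoadduct: 3-(benzyloxy)-4-bromo-ortho-benzoquinone carrying the phenolic oxygen of 30 at C5 (not isolated) | c9ccccc9COc1cc(OCc9ccccc9)c(Oc2cc(OCc9ccccc9)c(Oc3cc(OCc9ccccc9)c(OCc9ccccc9)c(OCc9ccccc9)c3Oc3cc(OCc9ccccc9)c(OC6=CC(=O)C(=O)C(OCc9ccccc9)=C6Br)c(OCc9ccccc9)c3)c(OCc9ccccc9)c2)c(OCc9ccccc9)c1 | intermediate
38 | benzyl-protected octamer with ring E as 3-(benzyloxy) ortho-quinone, the oxygen of 30 at quinone C5 and the oxygen of 35 at quinone C4 | c9ccccc9COc1cc(OCc9ccccc9)c(Oc2cc(OCc9ccccc9)c(Oc3cc(OCc9ccccc9)c(OCc9ccccc9)c(OCc9ccccc9)c3Oc3cc(OCc9ccccc9)c(OC6=CC(=O)C(=O)C(OCc9ccccc9)=C6Oc4cc(OCc9ccccc9)c(Oc5cc(OCc9ccccc9)c(OCc9ccccc9)c(OCc9ccccc9)c5Oc5cc(OCc9ccccc9)c(OCc9ccccc9)c(OCc9ccccc9)c5)c(OCc9ccccc9)c4)c(OCc9ccccc9)c3)c(OCc9ccccc9)c2)c(OCc9ccccc9)c1 | intermediate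
39 | benzyl-protected octamer with ring E as the catechol: 38 with its two carbonyls reduced to hydroxyls (not isolated) | c9ccccc9COc1cc(OCc9ccccc9)c(Oc2cc(OCc9ccccc9)c(Oc3cc(OCc9ccccc9)c(OCc9ccccc9)c(OCc9ccccc9)c3Oc3cc(OCc9ccccc9)c(Oc6cc(O)c(O)c(OCc9ccccc9)c6Oc4cc(OCc9ccccc9)c(Oc5cc(OCc9ccccc9)c(OCc9ccccc9)c(OCc9ccccc9)c5Oc5cc(OCc9ccccc9)c(OCc9ccccc9)c(OCc9ccccc9)c5)c(OCc9ccccc9)c4)c(OCc9ccccc9)c3)c(OCc9ccccc9)c2)c(OCc9ccccc9)c1 | intermediate
40 | CNP0206369.0, the free octamer with 21 hydroxyls | Oc1cc(O)c(Oc2cc(O)c(Oc3cc(O)c(O)c(O)c3Oc3cc(O)c(Oc4cc(O)c(O)c(O)c4Oc4cc(O)c(Oc5cc(O)c(O)c(O)c5Oc5cc(O)c(O)c(O)c5)c(O)c4)c(O)c3)c(O)c2)c(O)c1 | target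

## Step count and least certain steps

Total: 23 steps. Longest linear sequence: 10 steps (steps 4, 5, 11, 12, 13, 14, 15, 16, 22, 23); the chains through steps 7, 8, 9 and 10 into step 13 or into step 17 are equally long.

Step 22 (key step). The most likely failure is electron transfer from the electron-rich phenoxides to the quinone, which reduces the quinone and oxidises the phenols instead of joining them. Further risks are loss of site control between C5 and C4, exchange of the first aryloxy group by the second phenoxide, and attack of the ring F phenoxide through an ortho carbon instead of oxygen. Fallback: the quinone is given up and the D–E and E–F ethers are closed the way the fragments were made. The fallback sets out from 30 and 35 and returns at 40. 30 is coupled with 21 (CuI, picolinic acid, K3PO4, DMSO) to the ring A-to-E pentamer aldehyde F1. Baeyer–Villiger oxidation gives the pentamer formate F2 and, after methanolysis, the pentamer phenol F3 with its hydroxyl on ring E. 35 is converted with Tf2O and pyridine into the trimer triflate F4. F3 and F4 are joined by palladium-catalysed diaryl ether formation (Pd(OAc)2, a di-tert-butyl biaryl phosphine, K3PO4, toluene, 100 °C) to the fully benzylated octamer F5. Hydrogenolysis of F5 (H2, Pd/C) should give 40.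

Step 19. Copper-catalysed etherification may stall because the bromide of 19 has no activating group and the phenol of 33 is flanked by an aryloxy and a benzyloxy group; slow turnover then gives way to reduction of the bromide. Fallback: oxidative copper coupling with a boronic acid, setting out from 19 and 33 and returning at 34. 19 is converted by bromine–lithium exchange (n-BuLi, THF, −78 °C), B(OiPr)3 and acidic work-up into [3,4,5-tris(benzyloxy)phenyl]boronic acid F6. F6 is coupled with 33 under Chan–Lam conditions (Cu(OAc)2, pyridine, 4 Å molecular sieves, CH2Cl2, air, rt) to give 34.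

Step 10. The ring of 19 is deactivated by bromine, so formylation may be slow, and prolonged heating with POCl3 may cost benzyl groups. Fallback: the formyl group is introduced on the methyl ether series and the protecting groups are exchanged afterwards. The fallback sets out from 2 and a commercial arene and returns at 21; 19 remains the bromide for step 19 and is made as in step 9. Commercial 5-bromo-1,2,3-trimethoxybenzene F7 undergoes Rieche formylation (Cl2CHOMe, TiCl4, CH2Cl2, −78 → 0 °C) through the α-chloro ether F8 to 6-bromo-2,3,4-trimethoxybenzaldehyde F9. BBr3 (CH2Cl2, −78 °C → rt) gives 6-bromo-2,3,4-trihydroxybenzaldehyde F10, and benzylation with 2 (K2CO3, DMF, 60 °C) gives 21.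

Step 23. Hydrogenolysis of nineteen benzyl ethers may stop short as partly deprotected polyphenols adsorb on the catalyst, and the product may oxidise on contact with air during filtration. Fallback: reduction and debenzylation are separated and the benzyl groups are removed by a Lewis acid. The fallback sets out from 38 and returns at 40. 38 is reduced with Na2S2O4 (THF/H2O) to 39, which is isolated in this variant, and 39 is treated with BCl3 and pentamethylbenzene (CH2Cl2, −78 °C) to give 40.

## Further compounds

F1 | step 22 | ring A-to-E pentamer aldehyde: 2,3,4-tris(benzyloxy)-6-(aryloxy)benzaldehyde whose aryl group is 30 without its hydroxyl hydrogen | c9ccccc9COc1cc(OCc9ccccc9)c(Oc2cc(OCc9ccccc9)c(Oc3cc(OCc9ccccc9)c(OCc9ccccc9)c(OCc9ccccc9)c3Oc3cc(OCc9ccccc9)c(Oc6cc(OCc9ccccc9)c(OCc9ccccc9)c(OCc9ccccc9)c6C=O)c(OCc9ccccc9)c3)c(OCc9ccccc9)c2)c(OCc9ccccc9)c1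
F2 | step 22 | ring A-to-E pentamer aryl formate: F1 with OCHO in place of CHO | c9ccccc9COc1cc(OCc9ccccc9)c(Oc2cc(OCc9ccccc9)c(Oc3cc(OCc9ccccc9)c(OCc9ccccc9)c(OCc9ccccc9)c3Oc3cc(OCc9ccccc9)c(Oc6cc(OCc9ccccc9)c(OCc9ccccc9)c(OCc9ccccc9)c6OC=O)c(OCc9ccccc9)c3)c(OCc9ccccc9)c2)c(OCc9ccccc9)c1
F3 | step 22 | ring A-to-E pentamer phenol: F1 with OH in place of CHO | c9ccccc9COc1cc(OCc9ccccc9)c(Oc2cc(OCc9ccccc9)c(Oc3cc(OCc9ccccc9)c(OCc9ccccc9)c(OCc9ccccc9)c3Oc3cc(OCc9ccccc9)c(Oc6cc(OCc9ccccc9)c(OCc9ccccc9)c(OCc9ccccc9)c6O)c(OCc9ccccc9)c3)c(OCc9ccccc9)c2)c(OCc9ccccc9)c1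
F4 | step 22 | ring F-to-H trimer triflate: trifluoromethanesulfonate ester of 35 | O=S(=O)(Oc1cc(OCc9ccccc9)c(Oc2cc(OCc9ccccc9)c(OCc9ccccc9)c(OCc9ccccc9)c2Oc3cc(OCc9ccccc9)c(OCc9ccccc9)c(OCc9ccccc9)c3)c(OCc9ccccc9)c1)C(F)(F)F
F5 | step 22 | fully benzylated octamer: 40 with all 21 hydroxyls as benzyl ethers | c9ccccc9COc1cc(OCc9ccccc9)c(Oc2cc(OCc9ccccc9)c(Oc3cc(OCc9ccccc9)c(OCc9ccccc9)c(OCc9ccccc9)c3Oc3cc(OCc9ccccc9)c(Oc6cc(OCc9ccccc9)c(OCc9ccccc9)c(OCc9ccccc9)c6Oc4cc(OCc9ccccc9)c(Oc5cc(OCc9ccccc9)c(OCc9ccccc9)c(OCc9ccccc9)c5Oc5cc(OCc9ccccc9)c(OCc9ccccc9)c(OCc9ccccc9)c5)c(OCc9ccccc9)c4)c(OCc9ccccc9)c3)c(OCc9ccccc9)c2)c(OCc9ccccc9)c1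
F6 | step 19 | [3,4,5-tris(benzyloxy)phenyl]boronic acid | OB(O)c1cc(OCc9ccccc9)c(OCc9ccccc9)c(OCc9ccccc9)c1
F7 | step 10 | 5-bromo-1,2,3-trimethoxybenzene | COc1cc(Br)cc(OC)c1OC
F8 | step 10 | 1-bromo-2-[chloro(methoxy)methyl]-3,4,5-trimethoxybenzene (racemic) | COC(Cl)c1c(Br)cc(OC)c(OC)c1OC
F9 | step 10 | 6-bromo-2,3,4-trimethoxybenzaldehyde | O=Cc1c(Br)cc(OC)c(OC)c1OC
F10 | step 10 | 6-bromo-2,3,4-trihydroxybenzaldehyde | O=Cc1c(Br)cc(O)c(O)c1O
F0 | step 23 | none | none
A1 | alternative 1 | ring A-to-C trimer with a free hydroxyl on ring C next to the ring B aryloxy carbon and a tert-butyldimethylsilyl ether para to that hydroxyl | c9ccccc9COc1cc(OCc9ccccc9)c(Oc2cc(OCc9ccccc9)c(Oc3cc(O[Si](C)(C)C(C)(C)C)c(OCc9ccccc9)c(OCc9ccccc9)c3O)c(OCc9ccccc9)c2)c(OCc9ccccc9)c1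
A2 | alternative 1 | 2,3-bis(benzyloxy)-4-[(tert-butyldimethylsilyl)oxy]-4-[(E)-2-(aryloxy)ethenyl]cyclobut-2-en-1-one (racemic), aryl being the ring A-to-B unit of 24 | O=C1C(OCc9ccccc9)=C(OCc9ccccc9)C1(O[Si](C)(C)C(C)(C)C)/C=C/Oc2c(OCc9ccccc9)cc(Oc3c(OCc9ccccc9)cc(OCc9ccccc9)cc3OCc9ccccc9)cc2OCc9ccccc9
A3 | alternative 2 | octamer with ring A as dimethyl 2,4,6-trihydroxy-5-(aryloxy)benzene-1,3-dicarboxylate, aryl being the benzyl-protected ring B-to-H heptamer | COC(=O)c1c(O)c(C(=O)OC)c(O)c(Oc2cc(OCc9ccccc9)c(Oc3cc(OCc9ccccc9)c(OCc9ccccc9)c(OCc9ccccc9)c3Oc3cc(OCc9ccccc9)c(Oc4cc(OCc9ccccc9)c(OCc9ccccc9)c(OCc9ccccc9)c4Oc4cc(OCc9ccccc9)c(Oc5cc(OCc9ccccc9)c(OCc9ccccc9)c(OCc9ccccc9)c5Oc5cc(OCc9ccccc9)c(OCc9ccccc9)c(OCc9ccccc9)c5)c(OCc9ccccc9)c4)c(OCc9ccccc9)c3)c(OCc9ccccc9)c2)c1O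
A4 | alternative 2 | dimethyl 2-(aryloxy)propanedioate, aryl being the benzyl-protected ring B-to-H heptamer | COC(=O)C(C(=O)OC)Oc2cc(OCc9ccccc9)c(Oc3cc(OCc9ccccc9)c(OCc9ccccc9)c(OCc9ccccc9)c3Oc3cc(OCc9ccccc9)c(Oc4cc(OCc9ccccc9)c(OCc9ccccc9)c(OCc9ccccc9)c4Oc4cc(OCc9ccccc9)c(Oc5cc(OCc9ccccc9)c(OCc9ccccc9)c(OCc9ccccc9)c5Oc5cc(OCc9ccccc9)c(OCc9ccccc9)c(OCc9ccccc9)c5)c(OCc9ccccc9)c4)c(OCc9ccccc9)c3)c(OCc9ccccc9)c2
A5 | alternative 2 | dimethyl 3-oxopentanedioate (dimethyl 3-oxoglutarate) | COC(=O)CC(=O)CC(=O)OC
A6 | alternative 3 | benzyl-protected octamer with ring D as a free phenol at C3 and an ethyl ether at C5 | c9ccccc9COc1cc(OCc9ccccc9)c(Oc2cc(OCc9ccccc9)c(Oc3cc(OCc9ccccc9)c(OCc9ccccc9)c(OCc9ccccc9)c3Oc3cc(O)c(Oc4cc(OCc9ccccc9)c(OCc9ccccc9)c(OCc9ccccc9)c4Oc4cc(OCc9ccccc9)c(Oc5cc(OCc9ccccc9)c(OCc9ccccc9)c(OCc9ccccc9)c5Oc5cc(OCc9ccccc9)c(OCc9ccccc9)c(OCc9ccccc9)c5)c(OCc9ccccc9)c4)c(OCC)c3)c(OCc9ccccc9)c2)c(OCc9ccccc9)c1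
A7 | alternative 3 | 4-(aryloxy)-3-ethoxycyclobut-2-en-1-one (racemic), aryl being the benzyl-protected ring E-to-H tetramer | O=C1C=C(OCC)C1Oc4cc(OCc9ccccc9)c(OCc9ccccc9)c(OCc9ccccc9)c4Oc4cc(OCc9ccccc9)c(Oc5cc(OCc9ccccc9)c(OCc9ccccc9)c(OCc9ccccc9)c5Oc5cc(OCc9ccccc9)c(OCc9ccccc9)c(OCc9ccccc9)c5)c(OCc9ccccc9)c4
A8 | alternative 3 | ethynyl ether of the ring A-to-C trimer: 27 with its hydroxyl hydrogen replaced by an ethynyl group | C#COc3c(Oc2c(OCc9ccccc9)cc(Oc1c(OCc9ccccc9)cc(OCc9ccccc9)cc1OCc9ccccc9)cc2OCc9ccccc9)cc(OCc9ccccc9)c(OCc9ccccc9)c3OCc9ccccc9
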